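# Synthesis design for 2-hydroxy-6-(13-hydroxy-2-oxotridecyl)-4-methoxybenzoic acid (17)

## The problem

Compound 17 is a benzene ring with four substituents in a 1,2,4,6 pattern: a carboxyl group on C1, a free hydroxyl on C2, a methoxy group on C4, and on C6 a thirteen-carbon chain with a ketone at C2' and a primary alcohol at C13'. It has no second ring and no stereocentre, so the difficulty lies in regiochemistry and functional-group tolerance, not in stereocontrol. The carboxyl-bearing carbon is flanked by two ortho substituents, which makes C1 and C6 the least accessible positions for substitution on a preformed arene. The two phenolic oxygens must end up different, one free and one methylated. The ortho pairing of the acid with a 2-oxoalkyl arm makes 17 a latent isocoumarin: dehydrating acid closes the enol lactone, and heat or strong acid threatens decarboxylation of the electron-rich salicylic acid. The benzylic ketone lies between two enolisable methylenes that can condense with an aryl ester under strong base, and the remote primary alcohol must stay masked through all carbon–carbon bond formation. The enabling feature is the oxygen pattern along the carbon chain: the carboxyl carbon, C2, C4 and C2' carry oxygen on alternate carbons, with a single gap at C6. That gap is where an aldol acceptor carbonyl would have lost its oxygen on dehydration, so the C1–C6 bond can be made by intramolecular aldol condensation of a linear poly-β-carbonyl chain, provided the C2' carbonyl is kept out of the folding.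

## Retrosynthesis

**17 from 15 (through 16).** Only protecting-group bonds are cut: the acetonide that ties the carboxyl to the C2 oxygen, the dioxolane on C2' and the silyl ether on C13'. All three can be released in one flask, alkali first and dilute aqueous acid second. Alkali is applied while the ketone is still a ketal, so no enolate of the benzylic ketone can attack the aryl ester. The acid stage is run last, in a water-rich medium at room temperature, where the keto acid is favoured over its dehydrated lactone. The precursor 15 is neutral, fully protected and robust. The forward reaction must open a hindered, electron-rich benzodioxinone, which needs hot hydroxide, and must keep the final acid exposure mild. The carboxylic acid 16 is passed through without isolation.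

**15 from 14.** The C4–O–methyl bond is cut. In 14 the C2 oxygen is locked in the acetonide, so the phenol para to the carbonyl is the only free hydroxyl and methylation cannot go astray. The neighbouring option, a dimethyl ether with later selective dealkylation, would add a step and a Lewis acid.

**14 from 12 (key disconnection).** The arene bond C1–C6 (C4a–C5 of the benzodioxinone) is cut, together with the unsaturation created by dehydration. This returns the open-chain diketo-dioxinone 12, by way of the cyclic aldol 13. Cutting C6–C1' or the C1–carboxyl bond instead would require substitution at the most crowded position of an electron-rich arene and would deliver both oxygens in the same form. The aldol cut places all four substituents by construction and leaves exactly one phenol free. The precursor 12 is acyclic apart from its two protecting rings and is a 1,3-diketone, which is easy to assemble. The forward reaction must choose a single mode of folding. The dioxolane secures this, because 13 is then the only aldol of 12 that closes a ring larger than four atoms.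

**12 from 3 and 11.** The bond between the central methylene and the distal carbonyl of the 1,3-diketone is cut. Forward, this is a Claisen-type acylation of the dianion of keto-dioxinone 3, at its terminal carbon, by the Weinreb amide 11. The alternative cut next to the dioxinone would need a β,δ-dicarbonyl acylating agent that is less stable than 11. An N-methoxy-N-methyl amide is preferred to an acyl imidazole or acid chloride for two reasons: its tetrahedral adduct persists until the quench, and its α-protons are much less acidic. The lower acidity guards the β-dioxolane against ring opening by elimination.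

**3 from 1 and 2.** The bond between the γ-carbon of dioxinone 1 and the acetyl carbonyl of 2 is cut. Both are commercial, and the forward step is a γ-acylation of the dienolate of 1.

**11 from 10, and 10 from 9.** The amide C–N bond is traced back to methyl ester 10, and the dioxolane C–O bonds to β-keto ester 9. The β-keto ester is the first stage at which the future C2' ketone exists in an isolable form, so it is the natural point for masking. The forward ketalisation must spare a primary silyl ether, which calls for aprotic silyl-transfer conditions and rules out hot protic acid.

**9 from 6 and 7, and 6 from 4.** The C2–C3 bond of the β-keto ester is cut, giving the silyl-protected acid 6 and Meldrum's acid 7. The acyl Meldrum's acid 8 is the intermediate of this two-carbon homologation. Acid 6 comes from commercial 12-hydroxydodecanoic acid 4 through the bis-silylated ester 5. The carboxyl carbon of 4 becomes C2' of 17, and its eleven methylenes and hydroxyl become C3' to C13' with the terminal alcohol.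

## Roads not taken

**Alternative 1:** The aryl C6–C1' bond and the lactone C–O bond are cut. Forward, the carboxylate of 2,4-dimethoxybenzoic acid A1 directs a rhodium(III) catalyst to its only free ortho C–H bond. The keto sulfoxonium ylide A2, made from a silyl-protected derivative of 4, delivers a metal carbene that inserts, and the acid condenses onto the new ketone to give isocoumarin A3. Selective cleavage of the peri methyl ether, alkaline opening of the enol lactone and desilylation would then lead to 17.
- Merits: the arene is bought with both oxygens in place, regiochemistry is fixed by the single ortho C–H bond, and the route is convergent. It should be about three steps shorter than the chosen plan. Its endgame is also gentler on the keto acid, because no ketal has to be hydrolysed in acid after the carboxyl is free.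
- Weak points: both oxygens arrive as methyl ethers, so a chelation-controlled mono-dealkylation with a boron halide must be carried out in the presence of an enol lactone and a silyl ether. Electron-rich ortho-alkoxybenzoic acids are prone to protodecarboxylation under heated C–H activation conditions. The method has been shown mainly on simple benzoic acids.
- Comparison: the chosen plan concedes step count. Against that, its oxygens are differentiated by the ring-forming step itself and not by a later selective dealkylation, it uses no precious metal, and every step is an established transformation on this substrate class.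

**Alternative 2:** Two arene bonds, C5–C6 and C1–C2, are cut. Forward, the 1,3-dioxygenated silyl ketene acetal diene A4 and the ynoate A5 combine in a Diels–Alder reaction. The diene's methylene terminus bonds to the ynoate β-carbon and the ketene acetal carbon to the α-carbon, and loss of the acetal alkoxy group aromatises the adduct to benzoate A6.
- Merits: it is convergent, regiochemistry follows from polarity matching, and the free C2 hydroxyl and C4 methoxy arise directly, as they do in the chosen plan.
- Weak points: β-alkyl ynoates are sluggish dienophiles and need temperatures at which such dienes degrade. The ketone cannot be carried next to the propargylic methylene, so A5 holds it as a silyl-protected carbinol. This creates a stereocentre of no use and forces a late oxidation. Benzyl ether hydrogenolysis and saponification of a di-ortho-substituted methyl benzoate, with the ketone already free, follow. A5 itself needs several steps.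
- Comparison: this road is longer than the chosen plan and its endgame is harsher. Its one advantage is that it avoids dianion chemistry.

**Alternative 3:** The bond from C1 to the carboxyl carbon and the lactone C–O bond are cut. Forward, palladium inserts into the C–Br bond of bromo ketone A7, carbonylation installs the carboxyl carbon, and O-acylation of the ketone enolate closes isocoumarin A8.
- Merits: the oxygenated arene is bought, and the most hindered substituent is introduced last as a one-carbon unit.
- Weak points: the bromide is electron-rich and flanked on both sides, so oxidative addition will be slow. A toxic gas under pressure is needed. A7 requires regioselective bromination and a separate ketone synthesis. The product then faces the same selective dealkylation and lactone opening as in Alternative 1, but after more steps.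
- Comparison: it shares the gentle final acidification of Alternative 1 without its brevity. The chosen plan is at least as short and avoids the dealkylation.

Key step: step 7

Assumption: 17 has no stereocentre or other stereogenic element, so the requirement of a single stereoisomer is met by its constitution. The carbinol carbon of 13 is the only stereocentre on the route; it forms without control and is lost in the same flask.

## Route

Step 1
Reactants: 1 2,2,6-trimethyl-4H-1,3-dioxin-4-one; 2 acetyl chloride
Product: 3 2,2-dimethyl-6-(2-oxopropyl)-4H-1,3-dioxin-4-one
Conditions: LiHMDS, THF, −78 °C; then 2 (0.5 equiv relative to enolate), −78 → −20 °C; aq. NH4Cl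
Reagents that add atoms: none
Why: γ-Deprotonation of 1 gives the lithium dienolate, which is C-acylated at the γ-carbon by acetyl chloride (Claisen-type acylation of a vinylogous ester enolate); the second equivalent of enolate deprotonates the more acidic product and so protects it from double acylation.

Step 2
Reactants: 4 12-hydroxydodecanoic acid
Product: 6 12-(tert-butyldimethylsilyloxy)dodecanoic acid, via bis-silylated ester 5 (not isolated)
Conditions: TBSCl (2.2 equiv), imidazole, DMF, rt; then K2CO3, MeOH/THF/H2O, rt; 1 M HCl to pH 4–5, 0 °C
Reagents that add atoms: tert-butyldimethylsilyl chloride (TBSCl), CC(C)(C)[Si](C)(C)Cl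
Why: Silylation of both hydroxyl and carboxyl, followed by selective solvolysis of the much more labile silyl ester under carbonate, is the standard route to an ω-silyloxy acid; the primary silyl ether should tolerate the brief cold acidification.

Step 3
Reactants: 6 12-(tert-butyldimethylsilyloxy)dodecanoic acid; 7 Meldrum's acid (2,2-dimethyl-1,3-dioxane-4,6-dione)
Product: 9 methyl 14-(tert-butyldimethylsilyloxy)-3-oxotetradecanoate, via acyl Meldrum's acid 8 (not isolated)
Conditions: DCC, DMAP, CH2Cl2, 0 °C → rt; filter; then MeOH, toluene, 80 °C
Reagents that add atoms: methanol, CO
Why: Carbodiimide/DMAP C-acylation of Meldrum's acid gives 8, and its alcoholysis with loss of acetone and carbon dioxide is the classical Meldrum's acid route to β-keto esters; no strong acid or base is involved, so the silyl ether should survive.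

Step 4
Reactants: 9 methyl 14-(tert-butyldimethylsilyloxy)-3-oxotetradecanoate
Product: 10 methyl {2-[11-(tert-butyldimethylsilyloxy)undecyl]-1,3-dioxolan-2-yl}acetate
Conditions: TMSOCH2CH2OTMS, TMSOTf (cat.), CH2Cl2, −78 → −20 °C
Reagents that add atoms: 1,2-bis(trimethylsilyloxy)ethane, C[Si](C)(C)OCCO[Si](C)(C)C
Why: Noyori ketalisation: silyl triflate-catalysed exchange with the bis-silyl ether of the diol is driven by formation of hexamethyldisiloxane under aprotic, cold conditions, so the ketone is masked without the hot protic acid that would remove the primary silyl ether.

Step 5
Reactants: 10 methyl {2-[11-(tert-butyldimethylsilyloxy)undecyl]-1,3-dioxolan-2-yl}acetate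
Product: 11 2-{2-[11-(tert-butyldimethylsilyloxy)undecyl]-1,3-dioxolan-2-yl}-N-methoxy-N-methylacetamide
Conditions: MeNHOMe·HCl, iPrMgCl, THF, −20 → 0 °C
Reagents that add atoms: N,O-dimethylhydroxylamine hydrochloride, CNOC.Cl
Why: Aminolysis of the methyl ester by the chloromagnesium amide of N,O-dimethylhydroxylamine is a standard direct ester-to-Weinreb-amide conversion; the magnesium amide is a weak base and does not touch the ketal or the silyl ether.

Step 6
Reactants: 3 2,2-dimethyl-6-(2-oxopropyl)-4H-1,3-dioxin-4-one; 11 2-{2-[11-(tert-butyldimethylsilyloxy)undecyl]-1,3-dioxolan-2-yl}-N-methoxy-N-methylacetamide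
Product: 12 6-(5-{2-[11-(tert-butyldimethylsilyloxy)undecyl]-1,3-dioxolan-2-yl}-2,4-dioxopentyl)-2,2-dimethyl-4H-1,3-dioxin-4-one
Conditions: 3 (1.5 equiv), LDA (3.1 equiv), THF, −78 °C; then 11, −78 → −40 °C; aq. NH4Cl; product used promptly
Reagents that add atoms: none
Why: Two equivalents of LDA turn 3 into its dianion, which reacts at the more basic terminal carbon with the Weinreb amide (Claisen-type acylation of a keto-dioxinone dianion); the chelated tetrahedral adduct persists until the quench, so the new 1,3-diketone never meets excess base, and the low α-acidity of the amide disfavours β-elimination of the dioxolane oxygen.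

Step 7
Reactants: 12 6-(5-{2-[11-(tert-butyldimethylsilyloxy)undecyl]-1,3-dioxolan-2-yl}-2,4-dioxopentyl)-2,2-dimethyl-4H-1,3-dioxin-4-one
Product: 14 5-({2-[11-(tert-butyldimethylsilyloxy)undecyl]-1,3-dioxolan-2-yl}methyl)-7-hydroxy-2,2-dimethyl-4H-1,3-benzodioxin-4-one, via cyclic aldol adduct 13 (not isolated)
Conditions: Et3N (3 equiv), CH2Cl2, rt
Reagents that add atoms: none
Why: Triethylamine reversibly deprotonates the doubly activated methylenes of 12, and in the vinylogous enolate that spans the chain C2 carbonyl and the dioxinone, ring carbon C5 (the future arene C1) is nucleophilic. C5 adds to the distal ketone at C4 of the dioxopentyl chain (the future arene C6) to give the cyclic aldol 13; E1cB loss of water and enolisation of the remaining ring ketone then deliver phenol 14, with aromatisation as the driving force. The closest known reaction type is the amine- or carbonate-mediated biomimetic aldol aromatisation of diketo-dioxinones to isopropylidene-protected resorcylates. The one ring closed is the benzene ring, formed in a 6-(enolendo)-exo-trig aldol in which the attacked C=O is exocyclic to the new ring. No stereocentre remains, since the carbinol carbon of 13 is formed without control and erased by dehydration. The selectivity needed is regiochemical and chemoselective: among all enolate-carbon/ketone pairings in 12, only C5 onto chain C4 closes a ring larger than four atoms, because the third carbonyl is locked as the dioxolane and can act neither as acceptor nor as donor. The dioxinone carbonyl is a deactivated vinylogous carbonate that resists Claisen attack at room temperature, and retro-[4+2] loss of acetone to the acyl ketene, the entry to pyranones, needs heat, so only the aldol channel is open. The amine ionises the 1,3-dicarbonyl positions but not the methylene next to the ketal, which keeps β-elimination of the dioxolane oxygen from competing.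

Step 8
Reactants: 14 5-({2-[11-(tert-butyldimethylsilyloxy)undecyl]-1,3-dioxolan-2-yl}methyl)-7-hydroxy-2,2-dimethyl-4H-1,3-benzodioxin-4-one
Product: 15 5-({2-[11-(tert-butyldimethylsilyloxy)undecyl]-1,3-dioxolan-2-yl}methyl)-7-methoxy-2,2-dimethyl-4H-1,3-benzodioxin-4-one
Conditions: MeI, K2CO3, acetone, 40 °C
Reagents that add atoms: iodomethane, CI
Why: Williamson O-methylation of the only free phenol; the other phenolic oxygen is held in the acetonide, the para-acyl phenol is acidic enough for carbonate, and the ketal, silyl ether and dioxinone are inert to these conditions.

Step 9
Reactants: 15 5-({2-[11-(tert-butyldimethylsilyloxy)undecyl]-1,3-dioxolan-2-yl}methyl)-7-methoxy-2,2-dimethyl-4H-1,3-benzodioxin-4-one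
Product: 17 2-hydroxy-6-(13-hydroxy-2-oxotridecyl)-4-methoxybenzoic acid, via salicylic acid ketal 16 (not isolated)
Conditions: KOH, DMSO/H2O, 80 °C; then THF, aq. HCl (to pH 1), rt
Reagents that add atoms: potassium hydroxide, [K+].[OH-]; water, O
Why: Hydroxide adds to the aryl ester carbonyl of the benzodioxinone and the hemiketal fragment collapses to acetone and phenoxide (saponification of a salicylate acetonide), giving 16 as its potassium salt. Acidifying the same solution with dilute aqueous HCl then hydrolyses the dioxolane and the primary silyl ether (acetal hydrolysis and acidic desilylation) in a water-rich medium at room temperature, where the open keto acid is favoured over the dehydrated enol lactone.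

## Compound list

1 | 2,2,6-trimethyl-4H-1,3-dioxin-4-one | CC1=CC(=O)OC(C)(C)O1 | starting material
2 | acetyl chloride | CC(Cl)=O | starting material
3 | 2,2-dimethyl-6-(2-oxopropyl)-4H-1,3-dioxin-4-one | CC(=O)CC1=CC(=O)OC(C)(C)O1 | intermediate
4 | 12-hydroxydodecanoic acid | OCCCCCCCCCCCC(=O)O | starting material
5 | tert-butyldimethylsilyl 12-(tert-butyldimethylsilyloxy)dodecanoate (not isolated) | CC(C)(C)[Si](C)(C)OCCCCCCCCCCCC(=O)O[Si](C)(C)C(C)(C)C | intermediate
6 | 12-(tert-butyldimethylsilyloxy)dodecanoic acid | CC(C)(C)[Si](C)(C)OCCCCCCCCCCCC(=O)O | intermediate
7 | Meldrum's acid (2,2-dimethyl-1,3-dioxane-4,6-dione) | CC1(C)OC(=O)CC(=O)O1 | starting material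
8 | 5-[12-(tert-butyldimethylsilyloxy)-1-hydroxydodecylidene]-2,2-dimethyl-1,3-dioxane-4,6-dione (not isolated) | CC(C)(C)[Si](C)(C)OCCCCCCCCCCCC(O)=C1C(=O)OC(C)(C)OC1=O | intermediate
9 | methyl 14-(tert-butyldimethylsilyloxy)-3-oxotetradecanoate | COC(=O)CC(=O)CCCCCCCCCCCO[Si](C)(C)C(C)(C)C | intermediate
10 | methyl {2-[11-(tert-butyldimethylsilyloxy)undecyl]-1,3-dioxolan-2-yl}acetate | COC(=O)CC1(CCCCCCCCCCCO[Si](C)(C)C(C)(C)C)OCCO1 | intermediate
11 | 2-{2-[11-(tert-butyldimethylsilyloxy)undecyl]-1,3-dioxolan-2-yl}-N-methoxy-N-methylacetamide | CON(C)C(=O)CC1(CCCCCCCCCCCO[Si](C)(C)C(C)(C)C)OCCO1 | intermediate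
12 | 6-(5-{2-[11-(tert-butyldimethylsilyloxy)undecyl]-1,3-dioxolan-2-yl}-2,4-dioxopentyl)-2,2-dimethyl-4H-1,3-dioxin-4-one | CC1(C)OC(=O)C=C(O1)CC(=O)CC(=O)CC2(CCCCCCCCCCCO[Si](C)(C)C(C)(C)C)OCCO2 | intermediate
13 | 5-({2-[11-(tert-butyldimethylsilyloxy)undecyl]-1,3-dioxolan-2-yl}methyl)-5-hydroxy-2,2-dimethyl-5,6-dihydro-4H-1,3-benzodioxine-4,7(8H)-dione (racemic, not isolated) | CC1(C)OC(=O)C2=C(O1)CC(=O)CC2(O)CC3(CCCCCCCCCCCO[Si](C)(C)C(C)(C)C)OCCO3 | intermediate
14 | 5-({2-[11-(tert-butyldimethylsilyloxy)undecyl]-1,3-dioxolan-2-yl}methyl)-7-hydroxy-2,2-dimethyl-4H-1,3-benzodioxin-4-one | CC1(C)OC(=O)c2c(O1)cc(O)cc2CC3(CCCCCCCCCCCO[Si](C)(C)C(C)(C)C)OCCO3 | intermediate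
15 | 5-({2-[11-(tert-butyldimethylsilyloxy)undecyl]-1,3-dioxolan-2-yl}methyl)-7-methoxy-2,2-dimethyl-4H-1,3-benzodioxin-4-one | CC1(C)OC(=O)c2c(O1)cc(OC)cc2CC3(CCCCCCCCCCCO[Si](C)(C)C(C)(C)C)OCCO3 | intermediate
16 | 2-({2-[11-(tert-butyldimethylsilyloxy)undecyl]-1,3-dioxolan-2-yl}methyl)-6-hydroxy-4-methoxybenzoic acid (present as its potassium salt, not isolated) | COc1cc(O)c(C(=O)O)c(CC2(CCCCCCCCCCCO[Si](C)(C)C(C)(C)C)OCCO2)c1 | intermediate
17 | 2-hydroxy-6-(13-hydroxy-2-oxotridecyl)-4-methoxybenzoic acid | COc1cc(O)c(C(=O)O)c(CC(=O)CCCCCCCCCCCO)c1 | target

## Step count and least certain steps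

Total: 9 steps. Longest linear sequence: 8 steps (steps 2 to 9, from 4). Step 1 is a one-step branch that joins at step 6.

**Step 7 (key step).**
- Risk: carbon–carbon bond formation may be slow, because C5 of a dioxinone is a weak nucleophile. That would give time for β-elimination that opens the dioxolane, or for O-cyclisation, and the aldol 13 may be reluctant to dehydrate.
- Fallback: this sets out from 12 and routes the same aldol through an open-chain β-keto ester, whose α-carbon is a much better nucleophile. Heating 12 in toluene with methanol would expel acetone and trap the acyl ketene as methyl 8-{2-[11-(tert-butyldimethylsilyloxy)undecyl]-1,3-dioxolan-2-yl}-3,5,7-trioxooctanoate F1. Caesium carbonate in methanol, with brief acetic acid treatment to complete dehydration, would cyclise it to methyl 2-({2-[11-(tert-butyldimethylsilyloxy)undecyl]-1,3-dioxolan-2-yl}methyl)-4,6-dihydroxybenzoate F2. Methylation with one equivalent of iodomethane and carbonate should take place at the non-chelated para hydroxyl to give methyl 2-({2-[11-(tert-butyldimethylsilyloxy)undecyl]-1,3-dioxolan-2-yl}methyl)-6-hydroxy-4-methoxybenzoate F3. Saponification with hot potassium hydroxide returns to the route at 16, which is acidified as in step 9.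

**Step 6.**
- Risk: proton transfer from the amide α-methylene to the strongly basic dianion may outrun acylation, followed by opening of the dioxolane. The sensitive diketone 12 may also cyclise or decompose during work-up.
- Fallback: this sets out from 11 and 3 and replaces the Claisen acylation by an aldol addition and oxidation. Reduction of 11 with DIBAL-H would give {2-[11-(tert-butyldimethylsilyloxy)undecyl]-1,3-dioxolan-2-yl}acetaldehyde F4. The dianion of 3 adds to the aldehyde at −78 °C to give racemic 6-(5-{2-[11-(tert-butyldimethylsilyloxy)undecyl]-1,3-dioxolan-2-yl}-4-hydroxy-2-oxopentyl)-2,2-dimethyl-4H-1,3-dioxin-4-one F5. Dess–Martin oxidation then returns to the route at 12.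

**Step 4.**
- Risk: the silyl triflate may cleave or transfer the silyl ether, or ketalisation may stall because the β-keto ester rests partly as its enol or silyl enol ether.
- Fallback: this sets out from 9 and accepts loss of the silyl group. Azeotropic ketalisation with ethylene glycol and catalytic TsOH in benzene would give methyl [2-(11-hydroxyundecyl)-1,3-dioxolan-2-yl]acetate F6. Re-silylation with TBSCl and imidazole returns to the route at 10.

**Step 9.**
- Risk: the hindered acetonide may open incompletely. During the acid stage the liberated keto acid may dehydrate to the enol lactone, or the electron-rich salicylic acid may decarboxylate.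
- Fallback: this sets out from 15 and reverses the order, so that the last chemical event is alkaline. Dilute HCl in aqueous THF would remove the dioxolane and silyl ether while the carboxyl is still locked, giving 5-(13-hydroxy-2-oxotridecyl)-7-methoxy-2,2-dimethyl-4H-1,3-benzodioxin-4-one F7. Aqueous potassium hydroxide then opens the acetonide, and also any enol lactone formed by enolate O-acylation. Cold neutralisation to pH 3 returns to the route at 17. This order is second choice because the free ketone is then exposed to base next to an aryl ester.

## Further compounds

F1 | step 7 | methyl 8-{2-[11-(tert-butyldimethylsilyloxy)undecyl]-1,3-dioxolan-2-yl}-3,5,7-trioxooctanoate | COC(=O)CC(=O)CC(=O)CC(=O)CC1(CCCCCCCCCCCO[Si](C)(C)C(C)(C)C)OCCO1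
F2 | step 7 | methyl 2-({2-[11-(tert-butyldimethylsilyloxy)undecyl]-1,3-dioxolan-2-yl}methyl)-4,6-dihydroxybenzoate | COC(=O)c1c(O)cc(O)cc1CC1(CCCCCCCCCCCO[Si](C)(C)C(C)(C)C)OCCO1
F3 | step 7 | methyl 2-({2-[11-(tert-butyldimethylsilyloxy)undecyl]-1,3-dioxolan-2-yl}methyl)-6-hydroxy-4-methoxybenzoate | COC(=O)c1c(O)cc(OC)cc1CC1(CCCCCCCCCCCO[Si](C)(C)C(C)(C)C)OCCO1
F4 | step 6 | {2-[11-(tert-butyldimethylsilyloxy)undecyl]-1,3-dioxolan-2-yl}acetaldehyde | O=CCC1(CCCCCCCCCCCO[Si](C)(C)C(C)(C)C)OCCO1
F5 | step 6 | 6-(5-{2-[11-(tert-butyldimethylsilyloxy)undecyl]-1,3-dioxolan-2-yl}-4-hydroxy-2-oxopentyl)-2,2-dimethyl-4H-1,3-dioxin-4-one (racemic) | CC1(C)OC(=O)C=C(O1)CC(=O)CC(O)CC2(CCCCCCCCCCCO[Si](C)(C)C(C)(C)C)OCCO2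
F6 | step 4 | methyl [2-(11-hydroxyundecyl)-1,3-dioxolan-2-yl]acetate | COC(=O)CC1(CCCCCCCCCCCO)OCCO1
F7 | step 9 | 5-(13-hydroxy-2-oxotridecyl)-7-methoxy-2,2-dimethyl-4H-1,3-benzodioxin-4-one | CC1(C)OC(=O)c2c(O1)cc(OC)cc2CC(=O)CCCCCCCCCCCO
A1 | alternative 1 | 2,4-dimethoxybenzoic acid | COc1ccc(C(=O)O)c(OC)c1
A2 | alternative 1 | 1-[dimethyl(oxo)-λ6-sulfanylidene]-13-(triisopropylsilyloxy)tridecan-2-one | CS(C)(=O)=CC(=O)CCCCCCCCCCCO[Si](C(C)C)(C(C)C)C(C)C
A3 | alternative 1 | 6,8-dimethoxy-3-[11-(triisopropylsilyloxy)undecyl]isocoumarin | COc1cc(OC)c2C(=O)OC(CCCCCCCCCCCO[Si](C(C)C)(C(C)C)C(C)C)=Cc2c1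
A4 | alternative 2 | 1,3-dimethoxy-1-(trimethylsilyloxy)buta-1,3-diene | COC(=C)C=C(OC)O[Si](C)(C)C
A5 | alternative 2 | methyl 16-(benzyloxy)-5-(tert-butyldimethylsilyloxy)hexadec-2-ynoate (racemic) | COC(=O)C#CCC(O[Si](C)(C)C(C)(C)C)CCCCCCCCCCCOCc1ccccc1
A6 | alternative 2 | methyl 2-hydroxy-4-methoxy-6-[13-(benzyloxy)-2-(tert-butyldimethylsilyloxy)tridecyl]benzoate (racemic) | COC(=O)c1c(O)cc(OC)cc1CC(O[Si](C)(C)C(C)(C)C)CCCCCCCCCCCOCc1ccccc1
A7 | alternative 3 | 1-(2-bromo-3,5-dimethoxyphenyl)-13-(tert-butyldimethylsilyloxy)tridecan-2-one | COc1cc(OC)c(Br)c(CC(=O)CCCCCCCCCCCO[Si](C)(C)C(C)(C)C)c1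
A8 | alternative 3 | 6,8-dimethoxy-3-[11-(tert-butyldimethylsilyloxy)undecyl]isocoumarin | COc1cc(OC)c2C(=O)OC(CCCCCCCCCCCO[Si](C)(C)C(C)(C)C)=Cc2c1
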